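**Retrosynthetic overview**
1. The C2-symmetric 2,2'-biquinone is cut at its central C6–C6' bond into two copies of one C15 monomer, 2-hydroxy-3-methyl-6-(2-phenylethyl)-1,4-benzoquinone. One copy acts as acceptor (quinone) and the other as donor (its triol, made in the flask), and the adduct is oxidised to the target in the same pot.
2. Enabling feature: in each quinone ring (C1 carbonyl between C2–CH3 and C6, C3–OH, C4 carbonyl, C5–CH2CH2Ph) the biaryl carbon C6 is β to the C4 carbonyl, the one carbonyl not deactivated as a vinylogous acid by the C3 hydroxyl. In the reduced ring the same carbon is para to the C3–OH and ortho to the C1–OH, and it is the only unsubstituted ring carbon of the monomer.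
3. The monomer comes from para-oxidation of the symmetric resorcinol 2-methyl-5-(2-phenylethyl)benzene-1,3-diol (C4 and C6 equivalent, C2 blocked by methyl).
4. The resorcinol comes from 3,5-dimethoxy-4-methylbenzaldehyde and diethyl benzylphosphonate by olefination, hydrogenation and demethylation.
5. No ring is formed in the route: both six-membered carbocycles are bought as benzene rings and only change oxidation level (resorcinol to quinone in step 4, triol to quinone in step 5).

Key step: step 5

Assumption: the target SMILES defines no stereocentre and no axial descriptor, so the hindered biaryl axis is treated as unspecified and the product is expected as the racemate about this axis.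

**Route**

Step 1
Reactants: 1 3,5-dimethoxy-4-methylbenzaldehyde; 2 diethyl benzylphosphonate
Product: 3 (E)-1,3-dimethoxy-2-methyl-5-(2-phenylethenyl)benzene
Conditions: KOtBu (1.2 equiv), THF, 0 °C to rt
Reagents that add atoms: none
Why: Horner–Wadsworth–Emmons olefination of an aromatic aldehyde with a benzylphosphonate anion is reliable and should give the (E)-stilbene; the alkene geometry is of no consequence because the double bond is saturated in step 2.

Step 2
Reactants: 3 (E)-1,3-dimethoxy-2-methyl-5-(2-phenylethenyl)benzene
Product: 4 1,3-dimethoxy-2-methyl-5-(2-phenylethyl)benzene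
Conditions: H2 (1 atm), Pd/C (10%), EtOAc, rt
Reagents that add atoms: none
Why: Heterogeneous catalytic hydrogenation should saturate the stilbene C=C at 1 atm without touching the aryl methyl ethers or the arene rings.

Step 3
Reactants: 4 1,3-dimethoxy-2-methyl-5-(2-phenylethyl)benzene
Product: 5 2-methyl-5-(2-phenylethyl)benzene-1,3-diol
Conditions: BBr3 (3 equiv), CH2Cl2, −78 °C to rt; then H2O
Reagents that add atoms: none
Why: BBr3 cleavage of aryl methyl ethers (O–B complexation, then SN2 attack of bromide on the methyl group) is standard for resorcinol dimethyl ethers, and no other Lewis-basic or acid-labile group is present.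

Step 4
Reactants: 5 2-methyl-5-(2-phenylethyl)benzene-1,3-diol
Product: 6 2-hydroxy-3-methyl-6-(2-phenylethyl)-1,4-benzoquinone
Conditions: (KSO3)2NO (2.5 equiv), aq. KH2PO4, acetone, 0 °C to rt; then dil. HCl
Reagents that add atoms: potassium nitrosodisulfonate (Fremy's salt), [K+].[K+].[O]N(S(=O)(=O)[O-])S(=O)(=O)[O-]
Why: In the Teuber oxidation one equivalent of the nitroxide removes the phenolic hydrogen and a second adds para to that oxygen, then imidodisulfonate is lost to give the p-quinone while the other resorcinol hydroxyl becomes the 2-hydroxy group; C4 and C6 of 5 are equivalent and C2 is blocked, so only one regioisomer can form.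

Step 5
Reactants: 6 2-hydroxy-3-methyl-6-(2-phenylethyl)-1,4-benzoquinone (two molecules)
Product: 9 4,4'-dihydroxy-5,5'-dimethyl-2,2'-bis(2-phenylethyl)-[1,1'-bi(cyclohexa-1,4-diene)]-3,3',6,6'-tetrone, via triol 7 (not isolated), via biaryl hexaol 8 (not isolated)
Conditions: Zn dust (0.5 equiv), degassed AcOH, Ar, rt; then CF3CO2H, 40 °C; then FeCl3 (2.2 equiv), H2O, rt; dil. HCl work-up
Reagents that add atoms: none
Why: Zn reduces half of 6 to triol 7; under acid the unsubstituted C5 of 7 (para to the C2–OH, ortho to the C4–OH) attacks the unsubstituted C5 of protonated 6, which is β to the C1 carbonyl (the C4 carbonyl is deactivated as a vinylogous acid by the C2–OH), and tautomerisation of the adduct gives the biaryl hexaol 8, which FeCl3 oxidises at both rings to the bis(hydroxyquinone) 9. The closest known reaction types are the acid-mediated quinone–hydroquinone dehydrodimerisation of 2-alkoxy- and 2-hydroxy-1,4-benzoquinones to 2,2'-biquinones (the 5,5'-dimerisation of benzene-1,2,4-triol on oxidation belongs here) and the Brønsted-acid-catalysed conjugate arylation of quinones by phenols, which also delivers tetra-ortho-substituted biaryldiols. No ring is closed and no stereocentre is created; the new biaryl axis is formed as the racemate. The step needs C–C over C–O coupling, inter- over intramolecular arylation and a stop at the dimer: O-addition is reversible under acid whereas C-addition is made irreversible by aromatisation, the pendant phenyl ring is unactivated and far less nucleophilic than the triol ring, and since each monomer has a single free ring carbon the regiochemistry is fixed and the fully substituted dimer can neither oligomerise nor close to a dibenzofuran.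

**Compound list**
1 | 3,5-dimethoxy-4-methylbenzaldehyde | COc1cc(C=O)cc(OC)c1C | starting material
2 | diethyl benzylphosphonate | CCOP(=O)(Cc1ccccc1)OCC | starting material
3 | (E)-1,3-dimethoxy-2-methyl-5-(2-phenylethenyl)benzene | COc1cc(/C=C/c2ccccc2)cc(OC)c1C | intermediate
4 | 1,3-dimethoxy-2-methyl-5-(2-phenylethyl)benzene | COc1cc(CCc2ccccc2)cc(OC)c1C | intermediate
5 | 2-methyl-5-(2-phenylethyl)benzene-1,3-diol | Cc1c(O)cc(CCc2ccccc2)cc1O | intermediate
6 | 2-hydroxy-3-methyl-6-(2-phenylethyl)-1,4-benzoquinone | CC1=C(O)C(=O)C(CCc2ccccc2)=CC1=O | intermediate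
7 | 3-methyl-6-(2-phenylethyl)benzene-1,2,4-triol | Cc1c(O)c(O)c(CCc2ccccc2)cc1O | intermediate
8 | 3,3'-dimethyl-6,6'-bis(2-phenylethyl)-[1,1'-biphenyl]-2,2',4,4',5,5'-hexol | Cc1c(O)c(O)c(CCc2ccccc2)c(c1O)-c1c(CCc2ccccc2)c(O)c(O)c(C)c1O | intermediate
9 | 4,4'-dihydroxy-5,5'-dimethyl-2,2'-bis(2-phenylethyl)-[1,1'-bi(cyclohexa-1,4-diene)]-3,3',6,6'-tetrone | CC1=C(O)C(=O)C(CCc2ccccc2)=C(C2=C(CCc3ccccc3)C(=O)C(O)=C(C)C2=O)C1=O | target

**Summary**
Total step count: 5
Longest linear sequence: 5 steps (1 → 3 → 4 → 5 → 6 → 9)

**Steps most likely to fail**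

Step 5 (key step). The intermolecular conjugate arylation may stall because a tetra-ortho-substituted axis must form, so that the two monomers only exchange redox state and are returned as 6 on oxidation. The fallback sets out from compound 6 and comes back at compound 9; it moves the biaryl bond formation to a protected arene and a reductive coupling. Reductive methylation of 6 (Na2S2O4, then Me2SO4, K2CO3, acetone) should give 1,3,4-trimethoxy-2-methyl-5-(2-phenylethyl)benzene F1. Iodination at the single free position of the electron-rich ring (N-iodosuccinimide, cat. CF3CO2H, MeCN) should give 1-iodo-2,4,5-trimethoxy-3-methyl-6-(2-phenylethyl)benzene F2. Classical Ullmann homocoupling (activated Cu bronze, DMF, 150 °C) should give 2,2',4,4',5,5'-hexamethoxy-3,3'-dimethyl-6,6'-bis(2-phenylethyl)-1,1'-biphenyl F3. Oxidative demethylation of both rings with (NH4)2Ce(NO3)6 in MeCN/H2O should give 4,4'-dimethoxy-5,5'-dimethyl-2,2'-bis(2-phenylethyl)-[1,1'-bi(cyclohexa-1,4-diene)]-3,3',6,6'-tetrone F4. Hydrolysis of its two vinylogous esters (aq. NaOH, then HCl) should give 9.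

Step 4. Over-oxidation or radical self-coupling of the very electron-rich resorcinol may compete with clean para-oxygenation. The fallback sets out from compound 5 and comes back at compound 6; it brings in the third oxygen by formylation and Dakin oxidation. Vilsmeier–Haack formylation of 5 (POCl3, DMF, MeCN, 0 °C to rt, aqueous work-up) should give 2,4-dihydroxy-3-methyl-6-(2-phenylethyl)benzaldehyde F5. Dakin oxidation (H2O2, aq. NaOH) should give triol 7, which an FeCl3 work-up should oxidise to 6.

Step 3. Demethylation may stop at the mono-ether, or the Lewis acid may degrade the electron-rich ring. The fallback sets out from compound 4 and comes back at compound 6, bypassing the free resorcinol and step 4. Vilsmeier–Haack formylation of 4 (POCl3, DMF, 80 °C) should give 2,4-dimethoxy-3-methyl-6-(2-phenylethyl)benzaldehyde F6. Baeyer–Villiger oxidation and hydrolysis of the aryl formate (mCPBA, CH2Cl2; then aq. NaOH) should give 2,4-dimethoxy-3-methyl-6-(2-phenylethyl)phenol F7. Oxidation of this p-methoxyphenol with (NH4)2Ce(NO3)6 in MeCN/H2O should give 2-methoxy-3-methyl-6-(2-phenylethyl)cyclohexa-2,5-diene-1,4-dione F8. Hydrolysis of the vinylogous ester (aq. NaOH, then HCl) should give 6.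

Further compounds
F1 | step 5 | 1,3,4-trimethoxy-2-methyl-5-(2-phenylethyl)benzene | Cc1c(OC)c(OC)c(CCc2ccccc2)cc1OC
F2 | step 5 | 1-iodo-2,4,5-trimethoxy-3-methyl-6-(2-phenylethyl)benzene | Cc1c(OC)c(OC)c(CCc2ccccc2)c(I)c1OC
F3 | step 5 | 2,2',4,4',5,5'-hexamethoxy-3,3'-dimethyl-6,6'-bis(2-phenylethyl)-1,1'-biphenyl | Cc1c(OC)c(OC)c(CCc2ccccc2)c(c1OC)-c1c(CCc2ccccc2)c(OC)c(OC)c(C)c1OC
F4 | step 5 | 4,4'-dimethoxy-5,5'-dimethyl-2,2'-bis(2-phenylethyl)-[1,1'-bi(cyclohexa-1,4-diene)]-3,3',6,6'-tetrone | CC1=C(OC)C(=O)C(CCc2ccccc2)=C(C2=C(CCc3ccccc3)C(=O)C(OC)=C(C)C2=O)C1=O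
F5 | step 4 | 2,4-dihydroxy-3-methyl-6-(2-phenylethyl)benzaldehyde | Cc1c(O)cc(CCc2ccccc2)c(C=O)c1O
F6 | step 3 | 2,4-dimethoxy-3-methyl-6-(2-phenylethyl)benzaldehyde | COc1cc(CCc2ccccc2)c(C=O)c(OC)c1C
F7 | step 3 | 2,4-dimethoxy-3-methyl-6-(2-phenylethyl)phenol | COc1cc(CCc2ccccc2)c(O)c(OC)c1C
F8 | step 3 | 2-methoxy-3-methyl-6-(2-phenylethyl)cyclohexa-2,5-diene-1,4-dione | CC1=C(OC)C(=O)C(CCc2ccccc2)=CC1=O
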